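Everything rests on cutting the unfunctionalised CH2–CH2–CH2 tether (C3–C5 of the nonyl backbone, C1 being the CH2OAc carbon) between methine C2, which bears CH2OAc, and methine C6, which bears CH2OH. The key step exploits exactly this heteroatom-free tether. A nickel-electrocatalytic doubly decarboxylative coupling joins C4 to C5, merging two primary N-hydroxyphthalimide esters with loss of two CO2 into the complete acyclic C16 chain. Each precursor is an Evans-derived acid derivative holding one stereocentre: the east ester carries the acetate and the Z-allylic silyl ether, the west ester a silyloxymethyl and an allyl group. The butenolide ring arrives afterwards, intact, by B-alkyl Suzuki coupling.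

Key step: step 14

Atom numbering: C1 = CH2OAc carbon, C2 = acetoxymethyl-bearing methine, C3–C5 = tether, C6 = hydroxymethyl-bearing methine, C7–C9 = chain ending at C3 of the butenolide ring.
Remark: the CIP descriptors of both methines switch at the coupling (4S in the east ester becomes 2R, 3R in the west ester becomes 6S). This happens only because substituent priorities change; no bond at either centre is touched.
Assumption: the silyloxyacetone and the bromobutenolide building blocks are taken as catalogue chemicals.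

Step 1
Reactants: 1 (4-carboxybutyl)triphenylphosphonium bromide; 2 1-[(tert-butyldimethylsilyl)oxy]propan-2-one
Product: 4 (5Z)-7-[(tert-butyldimethylsilyl)oxy]-6-methylhept-5-enoic acid, via potassium ylide carboxylate 3 (not isolated)
Conditions: KN(SiMe3)2 (2 equiv per 1), THF, 0 °C to rt; then 2, −78 °C to rt; cold dilute HCl to pH 4–5
Reagents that add atoms: KN(SiMe3)2, C[Si](C)(C)[N-][Si](C)(C)C.[K+] (its potassium ion is held only by 3)
Why: Wittig olefination under salt-free kinetic control: the non-stabilised ylide 3 adds to the activated α-silyloxy ketone so that the CH2OSi arm plays the part of the aldehyde substituent in a cis-selective Wittig reaction, which should place the chain cis to CH2OSi (Z alkene), while the carboxylate is a spectator that later allows an acid–base separation from the phosphine oxide.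

Step 2
Reactants: 4 (5Z)-7-[(tert-butyldimethylsilyl)oxy]-6-methylhept-5-enoic acid; 5 (4R)-4-benzyl-1,3-oxazolidin-2-one
Product: 7 (4R)-4-benzyl-3-{(5Z)-7-[(tert-butyldimethylsilyl)oxy]-6-methylhept-5-enoyl}-1,3-oxazolidin-2-one, via mixed pivalic anhydride 6 (not isolated)
Conditions: PivCl, Et3N, THF, −20 °C; then LiCl, 5, −20 °C to rt
Reagents that add atoms: pivaloyl chloride, CC(C)(C)C(=O)Cl (its acyl group is held only by 6)
Why: Mixed-anhydride N-acylation of an Evans auxiliary: LiCl and Et3N render the carbamate nitrogen nucleophilic enough to attack the unhindered acyl carbon of 6 rather than the pivaloyl carbon, so no strong base meets the silyl ether or the Z alkene.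

Step 3
Reactants: 7 (4R)-4-benzyl-3-{(5Z)-7-[(tert-butyldimethylsilyl)oxy]-6-methylhept-5-enoyl}-1,3-oxazolidin-2-one; 8 tert-butyl acrylate
Product: 10 tert-butyl (4S,7Z)-4-{[(4R)-4-benzyl-2-oxo-1,3-oxazolidin-3-yl]carbonyl}-9-[(tert-butyldimethylsilyl)oxy]-8-methylnon-7-enoate, via chlorotitanium Z-enolate 9 (not isolated)
Conditions: TiCl4 (0.75 equiv) + Ti(OiPr)4 (0.25 equiv) to give TiCl3(OiPr), iPr2NEt, CH2Cl2, 0 °C; then 8, 0 °C; aq. NH4Cl
Reagents that add atoms: TiCl3(OiPr), CC(C)O[Ti](Cl)(Cl)Cl (held only by 9)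
Why: Evans chlorotitanium-enolate Michael addition: soft enolisation gives the chelated Z-enolate 9 whose one face is covered by the C4 benzyl group of the auxiliary, so the acrylate is taken up on the open face and the new methine is set as 4S, which is the spatial arrangement of C2 in the target.

Step 4
Reactants: 10 tert-butyl (4S,7Z)-4-{[(4R)-4-benzyl-2-oxo-1,3-oxazolidin-3-yl]carbonyl}-9-[(tert-butyldimethylsilyl)oxy]-8-methylnon-7-enoate
Product: 11 tert-butyl (4S,7Z)-9-[(tert-butyldimethylsilyl)oxy]-4-(hydroxymethyl)-8-methylnon-7-enoate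
Conditions: LiBH4, H2O (1 equiv), Et2O, 0 °C; pH 7 buffer
Reagents that add atoms: none
Why: Reductive removal of the auxiliary with LiBH4 is chemoselective because the exocyclic imide carbonyl is far more electrophilic than the hindered tert-butyl ester, and the cold, weakly basic medium does not enolise the adjacent stereocentre.

Step 5
Reactants: 11 tert-butyl (4S,7Z)-9-[(tert-butyldimethylsilyl)oxy]-4-(hydroxymethyl)-8-methylnon-7-enoate
Product: 12 tert-butyl (4S,7Z)-4-(acetoxymethyl)-9-[(tert-butyldimethylsilyl)oxy]-8-methylnon-7-enoate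
Conditions: Ac2O, pyridine, DMAP (cat), CH2Cl2, 0 °C to rt
Reagents that add atoms: acetic anhydride, CC(=O)OC(C)=O
Why: DMAP-catalysed acetylation of an unhindered primary alcohol installs the acetate of the target at once and removes any chance of δ-lactonisation onto the ester.

Step 6
Reactants: 12 tert-butyl (4S,7Z)-4-(acetoxymethyl)-9-[(tert-butyldimethylsilyl)oxy]-8-methylnon-7-enoate
Product: 14 (4S,7Z)-4-(acetoxymethyl)-9-[(tert-butyldimethylsilyl)oxy]-8-methylnon-7-enoic acid, via trimethylsilyl ester 13 (not isolated)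
Conditions: TMSOTf, 2,6-lutidine, CH2Cl2, 0 °C to rt; then aq. NaH2PO4 (pH 5)
Reagents that add atoms: trimethylsilyl triflate, C[Si](C)(C)OS(=O)(=O)C(F)(F)F (its silyl group is held only by 13)
Why: Silyl-triflate-mediated tert-butyl ester cleavage: O-silylation of the ester carbonyl triggers loss of 2-methylpropene under lutidine buffering, so no free strong acid reaches the allylic silyl ether or the acetate, and the labile silyl ester 13 is hydrolysed by the mildly acidic wash.

Step 7
Reactants: 14 (4S,7Z)-4-(acetoxymethyl)-9-[(tert-butyldimethylsilyl)oxy]-8-methylnon-7-enoic acid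
Product: 15 1,3-dioxoisoindolin-2-yl (4S,7Z)-4-(acetoxymethyl)-9-[(tert-butyldimethylsilyl)oxy]-8-methylnon-7-enoate (east redox-active ester)
Conditions: N-hydroxyphthalimide, DIC, DMAP (cat), CH2Cl2, rt
Reagents that add atoms: N-hydroxyphthalimide, O=C1c2ccccc2C(=O)N1O
Why: Steglich-type carbodiimide esterification with N-hydroxyphthalimide runs under neutral conditions that leave acetate, silyl ether, alkene and the remote stereocentre untouched.

Step 8
Reactants: 16 pent-4-enoic acid; 17 (4S)-4-benzyl-1,3-oxazolidin-2-one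
Product: 19 (4S)-4-benzyl-3-(pent-4-enoyl)-1,3-oxazolidin-2-one, via mixed pivalic anhydride 18 (not isolated)
Conditions: PivCl, Et3N, THF, −20 °C; then LiCl, 17, −20 °C to rt
Reagents that add atoms: pivaloyl chloride, CC(C)(C)C(=O)Cl (its acyl group is held only by 18)
Why: The same mixed-anhydride N-acylation of an Evans auxiliary applies, the amine/LiCl pair being too mild to move the terminal alkene into conjugation.

Step 9
Reactants: 19 (4S)-4-benzyl-3-(pent-4-enoyl)-1,3-oxazolidin-2-one; 20 tert-butyl bromoacetate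
Product: 22 tert-butyl (3R)-3-{[(4S)-4-benzyl-2-oxo-1,3-oxazolidin-3-yl]carbonyl}hex-5-enoate, via sodium Z-enolate 21 (not isolated)
Conditions: NaN(SiMe3)2, THF, −78 °C; then 20, −78 to −40 °C
Reagents that add atoms: NaN(SiMe3)2, C[Si](C)(C)[N-][Si](C)(C)C.[Na+] (its sodium ion is held only by 21)
Why: Evans asymmetric enolate alkylation: the chelated sodium Z-enolate 21 is shielded on one face by the C4 benzyl group, so the highly reactive bromoacetate enters from the other face and sets the methine as 3R, the spatial arrangement of C6 in the target.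

Step 10
Reactants: 22 tert-butyl (3R)-3-{[(4S)-4-benzyl-2-oxo-1,3-oxazolidin-3-yl]carbonyl}hex-5-enoate
Product: 23 tert-butyl (3R)-3-(hydroxymethyl)hex-5-enoate
Conditions: LiBH4, H2O (1 equiv), Et2O, 0 °C; cold pH 7 buffer
Reagents that add atoms: none
Why: LiBH4 reduction again singles out the imide carbonyl over the tert-butyl ester, and a cold neutral quench followed by immediate use of the crude alcohol should hold back closure of the γ-hydroxy ester to the γ-lactone.

Step 11
Reactants: 23 tert-butyl (3R)-3-(hydroxymethyl)hex-5-enoate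
Product: 24 tert-butyl (3R)-3-{[(tert-butyldimethylsilyl)oxy]methyl}hex-5-enoate
Conditions: crude 23, TBSCl, imidazole, CH2Cl2, 0 °C to rt
Reagents that add atoms: tert-butyldimethylsilyl chloride, CC(C)(C)[Si](C)(C)Cl
Why: Imidazole-promoted silylation of a primary alcohol is fast and blocks lactonisation for good, and the same silyl group as in the east half allows a single final deprotection.

Step 12
Reactants: 24 tert-butyl (3R)-3-{[(tert-butyldimethylsilyl)oxy]methyl}hex-5-enoate
Product: 26 (3R)-3-{[(tert-butyldimethylsilyl)oxy]methyl}hex-5-enoic acid, via trimethylsilyl ester 25 (not isolated)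
Conditions: TMSOTf, 2,6-lutidine, CH2Cl2, 0 °C to rt; then aq. NaH2PO4 (pH 5)
Reagents that add atoms: trimethylsilyl triflate, C[Si](C)(C)OS(=O)(=O)C(F)(F)F (its silyl group is held only by 25)
Why: Silyl-triflate-mediated tert-butyl ester cleavage as in step 6 avoids protic acid, which would strip the primary silyl ether and let the γ-hydroxy acid lactonise.

Step 13
Reactants: 26 (3R)-3-{[(tert-butyldimethylsilyl)oxy]methyl}hex-5-enoic acid
Product: 27 1,3-dioxoisoindolin-2-yl (3R)-3-{[(tert-butyldimethylsilyl)oxy]methyl}hex-5-enoate (west redox-active ester)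
Conditions: N-hydroxyphthalimide, DIC, DMAP (cat), CH2Cl2, rt
Reagents that add atoms: N-hydroxyphthalimide, O=C1c2ccccc2C(=O)N1O
Why: Steglich-type carbodiimide esterification gives the second redox-active ester under neutral conditions without risk to the β-stereocentre.

Step 14
Reactants: 15 east redox-active ester; 27 west redox-active ester
Product: 28 (2R,6S)-2-{(3Z)-5-[(tert-butyldimethylsilyl)oxy]-4-methylpent-3-en-1-yl}-6-{[(tert-butyldimethylsilyl)oxy]methyl}non-8-en-1-yl acetate
Conditions: 15 (1 equiv), 27 (3 equiv), NiCl2·6H2O (20 mol %), 2,2′:6′,2″-terpyridine (20 mol %), AgNO3 (0.3 equiv), NMP, Mg anode/reticulated vitreous carbon cathode, undivided cell, constant current, rt; dilute HCl work-up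
Reagents that add atoms: none
Why: Terpyridine-ligated nickel, reduced at the silver-conditioned carbon cathode from the divalent to a low-valent state while the Mg anode is consumed, passes single electrons to both N-acyloxyphthalimides, which expel phthalimide anion and CO2 to give the primary radicals at C4 (from 15) and C5 (from 27). Nickel captures the two radicals in turn and the resulting dialkyl trivalent nickel species releases the C4–C5 bond by reductive elimination. This is the known nickel-electrocatalytic doubly decarboxylative C(sp3)–C(sp3) cross-coupling of two primary redox-active esters, the reductive counterpart of a mixed Kolbe electrolysis. No ring closes and no stereocentre is created: C2 lies two carbons from its radical site, and C6, although directly attached to radical carbon C5, could only be scrambled by β-hydride elimination and re-insertion at nickel, for which the tridentate ligand leaves no free site. The step needs cross- over homo-selectivity, secured statistically by a threefold excess of the shorter-made 27 so that 15 ends up mainly in the cross product, whose single acetate sets its polarity apart from both dimers. It also needs radical capture to outrun side reactions, which the substrates favour because the C4 radical is a 6-heptenyl type with only a slow 6-exo closure onto the trisubstituted alkene, the C5 radical is a 4-pentenyl type with no viable closure, and the reducible, radical-accepting butenolide is still absent.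

Step 15
Reactants: 28 coupled C16 chain with terminal allyl group; 29 3-bromofuran-2(5H)-one
Product: 31 (2R,6S)-2-{(3Z)-5-[(tert-butyldimethylsilyl)oxy]-4-methylpent-3-en-1-yl}-6-{[(tert-butyldimethylsilyl)oxy]methyl}-9-(2-oxo-2,5-dihydrofuran-3-yl)nonyl acetate, via B-alkyl-9-BBN borane 30 (not isolated)
Conditions: 9-BBN (1.3 equiv), THF, 0 °C to rt; then H2O, 29, Pd(dppf)Cl2 (5 mol %), AsPh3 (10 mol %), Cs2CO3, DMF, rt
Reagents that add atoms: 9-borabicyclo[3.3.1]nonane, B1C2CCCC1CCC2 (its boryl group is held only by 30)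
Why: 9-BBN hydroborates the monosubstituted terminal alkene far faster than the trisubstituted allylic one and places boron at the terminus, and the B-alkyl Suzuki–Miyaura coupling of 30 with the α-bromo-enoate C–Br bond of 29 under the room-temperature protocol established for α-halo-α,β-unsaturated carbonyl compounds should deliver the intact butenolide ring at C9 without touching the acetate.

Step 16
Reactants: 31 bis-silyl ether of the target
Product: 32 (2R,6S)-6-(hydroxymethyl)-2-[(3Z)-5-hydroxy-4-methylpent-3-en-1-yl]-9-(2-oxo-2,5-dihydrofuran-3-yl)nonyl acetate (target CNP0325245.2)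
Conditions: HF·pyridine, extra pyridine, THF, 0 °C to rt (polypropylene vessel); aq. NaHCO3
Reagents that add atoms: none
Why: Fluoride-driven desilylation in a buffered acidic medium cleaves both primary silyl ethers, whereas the acetate, the base-sensitive butenolide and the Z-allylic alcohol tolerate HF·pyridine and the liberated hydroxyls are too remote from the acetate for acyl migration.

Compound list
1 | (4-carboxybutyl)triphenylphosphonium bromide | OC(=O)CCCC[P+](c1ccccc1)(c1ccccc1)c1ccccc1.[Br-] | starting material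
2 | 1-[(tert-butyldimethylsilyl)oxy]propan-2-one | CC(=O)CO[Si](C)(C)C(C)(C)C | starting material
3 | potassium 5-(triphenyl-λ5-phosphanylidene)pentanoate | [K+].[O-]C(=O)CCCC=P(c1ccccc1)(c1ccccc1)c1ccccc1 | intermediate
4 | (5Z)-7-[(tert-butyldimethylsilyl)oxy]-6-methylhept-5-enoic acid | OC(=O)CCC/C=C(/C)CO[Si](C)(C)C(C)(C)C | intermediate
5 | (4R)-4-benzyl-1,3-oxazolidin-2-one | O=C1OC[C@@H](Cc2ccccc2)N1 | starting material
6 | (5Z)-7-[(tert-butyldimethylsilyl)oxy]-6-methylhept-5-enoic pivalic anhydride | CC(C)(C)C(=O)OC(=O)CCC/C=C(/C)CO[Si](C)(C)C(C)(C)C | intermediate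
7 | (4R)-4-benzyl-3-{(5Z)-7-[(tert-butyldimethylsilyl)oxy]-6-methylhept-5-enoyl}-1,3-oxazolidin-2-one | O=C1OC[C@@H](Cc2ccccc2)N1C(=O)CCC/C=C(/C)CO[Si](C)(C)C(C)(C)C | intermediate
8 | tert-butyl acrylate | C=CC(=O)OC(C)(C)C | starting material
9 | dichloro(isopropoxy)titanium Z-enolate of 7 | O=C1OC[C@@H](Cc2ccccc2)N1/C(O[Ti](Cl)(Cl)OC(C)C)=C/CC/C=C(/C)CO[Si](C)(C)C(C)(C)C | intermediate
10 | tert-butyl (4S,7Z)-4-{[(4R)-4-benzyl-2-oxo-1,3-oxazolidin-3-yl]carbonyl}-9-[(tert-butyldimethylsilyl)oxy]-8-methylnon-7-enoate | O=C1OC[C@@H](Cc2ccccc2)N1C(=O)[C@@H](CC/C=C(/C)CO[Si](C)(C)C(C)(C)C)CCC(=O)OC(C)(C)C | intermediate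
11 | tert-butyl (4S,7Z)-9-[(tert-butyldimethylsilyl)oxy]-4-(hydroxymethyl)-8-methylnon-7-enoate | OC[C@@H](CC/C=C(/C)CO[Si](C)(C)C(C)(C)C)CCC(=O)OC(C)(C)C | intermediate
12 | tert-butyl (4S,7Z)-4-(acetoxymethyl)-9-[(tert-butyldimethylsilyl)oxy]-8-methylnon-7-enoate | CC(=O)OC[C@@H](CC/C=C(/C)CO[Si](C)(C)C(C)(C)C)CCC(=O)OC(C)(C)C | intermediate
13 | trimethylsilyl (4S,7Z)-4-(acetoxymethyl)-9-[(tert-butyldimethylsilyl)oxy]-8-methylnon-7-enoate | CC(=O)OC[C@@H](CC/C=C(/C)CO[Si](C)(C)C(C)(C)C)CCC(=O)O[Si](C)(C)C | intermediate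
14 | (4S,7Z)-4-(acetoxymethyl)-9-[(tert-butyldimethylsilyl)oxy]-8-methylnon-7-enoic acid | CC(=O)OC[C@@H](CC/C=C(/C)CO[Si](C)(C)C(C)(C)C)CCC(=O)O | intermediate
15 | 1,3-dioxoisoindolin-2-yl (4S,7Z)-4-(acetoxymethyl)-9-[(tert-butyldimethylsilyl)oxy]-8-methylnon-7-enoate | CC(=O)OC[C@@H](CC/C=C(/C)CO[Si](C)(C)C(C)(C)C)CCC(=O)ON1C(=O)c2ccccc2C1=O | intermediate
16 | pent-4-enoic acid | OC(=O)CCC=C | starting material
17 | (4S)-4-benzyl-1,3-oxazolidin-2-one | O=C1OC[C@H](Cc2ccccc2)N1 | starting material
18 | pent-4-enoic pivalic anhydride | CC(C)(C)C(=O)OC(=O)CCC=C | intermediate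
19 | (4S)-4-benzyl-3-(pent-4-enoyl)-1,3-oxazolidin-2-one | O=C1OC[C@H](Cc2ccccc2)N1C(=O)CCC=C | intermediate
20 | tert-butyl bromoacetate | BrCC(=O)OC(C)(C)C | starting material
21 | sodium Z-enolate of 19 | O=C1OC[C@H](Cc2ccccc2)N1/C([O-])=C/CC=C.[Na+] | intermediate
22 | tert-butyl (3R)-3-{[(4S)-4-benzyl-2-oxo-1,3-oxazolidin-3-yl]carbonyl}hex-5-enoate | O=C1OC[C@H](Cc2ccccc2)N1C(=O)[C@H](CC=C)CC(=O)OC(C)(C)C | intermediate
23 | tert-butyl (3R)-3-(hydroxymethyl)hex-5-enoate | OC[C@H](CC=C)CC(=O)OC(C)(C)C | intermediate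
24 | tert-butyl (3R)-3-{[(tert-butyldimethylsilyl)oxy]methyl}hex-5-enoate | CC(C)(C)[Si](C)(C)OC[C@H](CC=C)CC(=O)OC(C)(C)C | intermediate
25 | trimethylsilyl (3R)-3-{[(tert-butyldimethylsilyl)oxy]methyl}hex-5-enoate | CC(C)(C)[Si](C)(C)OC[C@H](CC=C)CC(=O)O[Si](C)(C)C | intermediate
26 | (3R)-3-{[(tert-butyldimethylsilyl)oxy]methyl}hex-5-enoic acid | CC(C)(C)[Si](C)(C)OC[C@H](CC=C)CC(=O)O | intermediate
27 | 1,3-dioxoisoindolin-2-yl (3R)-3-{[(tert-butyldimethylsilyl)oxy]methyl}hex-5-enoate | CC(C)(C)[Si](C)(C)OC[C@H](CC=C)CC(=O)ON1C(=O)c2ccccc2C1=O | intermediate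
28 | (2R,6S)-2-{(3Z)-5-[(tert-butyldimethylsilyl)oxy]-4-methylpent-3-en-1-yl}-6-{[(tert-butyldimethylsilyl)oxy]methyl}non-8-en-1-yl acetate | CC(=O)OC[C@@H](CC/C=C(/C)CO[Si](C)(C)C(C)(C)C)CCC[C@H](CO[Si](C)(C)C(C)(C)C)CC=C | intermediate
29 | 3-bromofuran-2(5H)-one | O=C1OCC=C1Br | starting material
30 | 9-alkyl-9-borabicyclo[3.3.1]nonane formed from 28 by anti-Markovnikov hydroboration at C9 | CC(=O)OC[C@@H](CC/C=C(/C)CO[Si](C)(C)C(C)(C)C)CCC[C@H](CO[Si](C)(C)C(C)(C)C)CCCB1C2CCCC1CCC2 | intermediate
31 | (2R,6S)-2-{(3Z)-5-[(tert-butyldimethylsilyl)oxy]-4-methylpent-3-en-1-yl}-6-{[(tert-butyldimethylsilyl)oxy]methyl}-9-(2-oxo-2,5-dihydrofuran-3-yl)nonyl acetate | CC(=O)OC[C@@H](CC/C=C(/C)CO[Si](C)(C)C(C)(C)C)CCC[C@H](CO[Si](C)(C)C(C)(C)C)CCCC1=CCOC1=O | intermediate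
32 | (2R,6S)-6-(hydroxymethyl)-2-[(3Z)-5-hydroxy-4-methylpent-3-en-1-yl]-9-(2-oxo-2,5-dihydrofuran-3-yl)nonyl acetate | CC(=O)OC[C@@H](CC/C=C(/C)CO)CCC[C@H](CO)CCCC1=CCOC1=O | target

Total step count: 16. Longest linear sequence: 10 steps (steps 1–7, then 14–16). The west branch (steps 8–13) is 6 steps before the union.

Steps most likely to fail

Step 14. The two radicals may pair statistically into homo-dimers. They may also be quenched by hydrogen-atom abstraction, including 1,5-transfer from the allylic CH2 of the east arm. Nickel hydride from β-hydride elimination may move the terminal alkene or erode C6. The fallback pairs one radical precursor with a preformed carbon nucleophile instead of two radicals; it sets out from 27 and 15 and comes back at 28. Visible-light decarboxylative iodination of 27 (LiI, catalytic PPh3, blue light, acetone) would give the primary iodide F1. Iodine–zinc exchange (Et2Zn, catalytic CuI, 50 °C, then removal of volatiles) would turn it into the dialkylzinc F2. A nickel-catalysed decarboxylative Negishi alkyl–alkyl coupling of F2 with 15 (NiCl2(dme), 4,4′-di-tert-butyl-2,2′-bipyridine, THF/DMF, rt) would then form the same C4–C5 bond without a statistical component.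

Step 15. Aqueous carbonate may open or γ-deprotonate the bromobutenolide faster than transmetalation occurs. The alkylpalladium species may be lost through β-hydride elimination, and the borane through protodeboronation. The fallback builds the butenolide by enolate alkylation and sulfoxide elimination instead of cross-coupling; it sets out from 28 and comes back at 31.
- Borane 30 would be oxidised with NaBO3·4H2O to the primary alcohol F3.
- An Appel-type iodination (I2, PPh3, imidazole) would convert F3 into the primary iodide F4.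
- Commercial 3-(phenylsulfanyl)oxolan-2-one would be deprotonated with LiN(SiMe3)2 (THF/DMPU, −78 °C) to its lithium enolate F5.
- Alkylation of F5 with F4 would give the α-phenylsulfanyl lactone F6.
- One equivalent of mCPBA at −78 °C, where sulfur is oxidised faster than the trisubstituted alkene, would give the sulfoxide F7.
- Thermal syn-elimination of F7 in refluxing toluene should place the double bond inside the ring.

Step 3. The titanium Lewis acid may strip or ionise the allylic silyl ether. The long-chain enolate may also add sluggishly, so that acrylate oligomerisation competes. The fallback replaces the conjugate addition by a Lewis-acid-free allylation followed by oxidation of the allyl terminus; it sets out from 7 and comes back at 14.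
- NaN(SiMe3)2 (THF, −78 °C) would give the sodium Z-enolate F8.
- Evans allylation with allyl iodide, entering from the same open face, would give the allyl imide F9.
- LiBH4 cleavage would give the alcohol F10, and acetylation the acetate F11.
- 9-BBN would hydroborate only the terminal alkene to the borane F12.
- NaBO3·4H2O would give the primary alcohol F13.
- TEMPO/PhI(OAc)2 in aqueous MeCN would carry F13 through the aldehyde F14 to the acid.

Further compounds
F1 | step 14 | tert-butyl{[(2S)-2-(iodomethyl)pent-4-en-1-yl]oxy}dimethylsilane | CC(C)(C)[Si](C)(C)OC[C@H](CC=C)CI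
F2 | step 14 | bis[(2S)-2-{[(tert-butyldimethylsilyl)oxy]methyl}pent-4-en-1-yl]zinc | CC(C)(C)[Si](C)(C)OC[C@H](CC=C)C[Zn]C[C@@H](CC=C)CO[Si](C)(C)C(C)(C)C
F3 | step 15 | (2R,6S)-2-{(3Z)-5-[(tert-butyldimethylsilyl)oxy]-4-methylpent-3-en-1-yl}-6-{[(tert-butyldimethylsilyl)oxy]methyl}-9-hydroxynonyl acetate | CC(=O)OC[C@@H](CC/C=C(/C)CO[Si](C)(C)C(C)(C)C)CCC[C@H](CO[Si](C)(C)C(C)(C)C)CCCO
F4 | step 15 | (2R,6S)-2-{(3Z)-5-[(tert-butyldimethylsilyl)oxy]-4-methylpent-3-en-1-yl}-6-{[(tert-butyldimethylsilyl)oxy]methyl}-9-iodononyl acetate | CC(=O)OC[C@@H](CC/C=C(/C)CO[Si](C)(C)C(C)(C)C)CCC[C@H](CO[Si](C)(C)C(C)(C)C)CCCI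
F5 | step 15 | lithium enolate of 3-(phenylsulfanyl)oxolan-2-one | [Li+].[O-]C1=C(Sc2ccccc2)CCO1
F6 | step 15 | 9-[2-oxo-3-(phenylsulfanyl)oxolan-3-yl] analogue of F4, both epimers at the lactone carbon | CC(=O)OC[C@@H](CC/C=C(/C)CO[Si](C)(C)C(C)(C)C)CCC[C@H](CO[Si](C)(C)C(C)(C)C)CCCC1(Sc2ccccc2)CCOC1=O
F7 | step 15 | sulfoxide of F6 | CC(=O)OC[C@@H](CC/C=C(/C)CO[Si](C)(C)C(C)(C)C)CCC[C@H](CO[Si](C)(C)C(C)(C)C)CCCC1(S(=O)c2ccccc2)CCOC1=O
F8 | step 3 | sodium Z-enolate of 7 | O=C1OC[C@@H](Cc2ccccc2)N1/C([O-])=C/CC/C=C(/C)CO[Si](C)(C)C(C)(C)C.[Na+]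
F9 | step 3 | (4R)-4-benzyl-3-{(2S,5Z)-2-allyl-7-[(tert-butyldimethylsilyl)oxy]-6-methylhept-5-enoyl}-1,3-oxazolidin-2-one | O=C1OC[C@@H](Cc2ccccc2)N1C(=O)[C@@H](CC/C=C(/C)CO[Si](C)(C)C(C)(C)C)CC=C
F10 | step 3 | (2S,5Z)-2-allyl-7-[(tert-butyldimethylsilyl)oxy]-6-methylhept-5-en-1-ol | OC[C@@H](CC/C=C(/C)CO[Si](C)(C)C(C)(C)C)CC=C
F11 | step 3 | (2S,5Z)-2-allyl-7-[(tert-butyldimethylsilyl)oxy]-6-methylhept-5-en-1-yl acetate | CC(=O)OC[C@@H](CC/C=C(/C)CO[Si](C)(C)C(C)(C)C)CC=C
F12 | step 3 | 9-alkyl-9-borabicyclo[3.3.1]nonane formed from F11 at the allyl terminus | CC(=O)OC[C@@H](CC/C=C(/C)CO[Si](C)(C)C(C)(C)C)CCCB1C2CCCC1CCC2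
F13 | step 3 | (2S,5Z)-7-[(tert-butyldimethylsilyl)oxy]-2-(3-hydroxypropyl)-6-methylhept-5-en-1-yl acetate | CC(=O)OC[C@@H](CC/C=C(/C)CO[Si](C)(C)C(C)(C)C)CCCO
F14 | step 3 | (2S,5Z)-7-[(tert-butyldimethylsilyl)oxy]-6-methyl-2-(3-oxopropyl)hept-5-en-1-yl acetate | CC(=O)OC[C@@H](CC/C=C(/C)CO[Si](C)(C)C(C)(C)C)CCC=O
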